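**Retrosynthetic overview**

1. Numbering: C11 is the acetoxymethyl carbon; ring carbons run C1 (quaternary) – C2H2 – C3H(OAc) – C4H(OH) – C5Me2 – C6 (quaternary) – C7H2 – C8H – C9H – C10(CH3); C12 is the cage CH(OAc), bonded to C6 and C10. Ring A is C1–C6; O3, O4, O11 and O12 are the oxygens on those carbons.
2. The strategy rests on C12: a CH–OAc carbon bonded directly to cyclopropane carbon C10 inside the tricyclo[2.2.1.0]heptane cage (C1, C6, C7, C8, C9, C10, C12; three-membered ring C8–C9–C10). This is a cyclopropylcarbinyl acetate, the capture product of a 5-norbornen-2-yl cation, so C8–C10 and C12–O are cut together to an exo C8 brosylate with a C10=C12 alkene.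
3. The norbornene (bridge C1, bridgeheads C6 and C9) comes from an O11–SiMe2–vinyl tethered Diels–Alder reaction of a ring A-fused 5,5-disubstituted cyclopentadiene; Tamao oxidation turns the tether into the exo C8 hydroxyl.
4. The cyclopentadiene comes from a bridged C11(=O)–O3 lactone (allylsilane closure onto the C6 ketone, then dehydration). Ring A is closed by aldol addition of the lactone enolate C1 to the C6 aldehyde, and the lactone bridge forces C11 and O3 cis. D-pantolactone supplies C3–C6 and the C4 configuration; a 2-(ethoxycarbonyl)allyl unit supplies C1, C2, C9 and C11.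
5. Ring order: temporary lactone, ring A, cyclopentadiene ring, norbornene (two rings in one step), cyclopropane. O3 is acetylated before the cycloaddition and O4 is freed last.

Key step: step 16

Remark: D-(−)-pantolactone, ethyl 2-(bromomethyl)acrylate, 2-bromo-3-(trimethylsilyl)prop-1-ene and chloro(dimethyl)vinylsilane are taken as purchased. Centres that are erased later (C1 before ring A closure, the C6 carbinols) are left undefined.

**Route**

Step 1
Reactants: 1 D-(−)-pantolactone, (3R)-3-hydroxy-4,4-dimethyloxolan-2-one
Product: 2 (3R)-3-(tert-butyldimethylsilyloxy)-4,4-dimethyloxolan-2-one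
Conditions: TBSCl, imidazole, DMF, rt
Reagents that add atoms: tert-butyldimethylsilyl chloride, CC(C)(C)[Si](C)(C)Cl
Why: Silyl ether formation at the only hydroxyl gives a bulky, non-chelating O4 group that later steers the addition at C3; the C4 centre comes unchanged from the chiral pool.

Step 2
Reactants: 2 (3R)-3-(tert-butyldimethylsilyloxy)-4,4-dimethyloxolan-2-one
Product: 3 (3R)-3-(tert-butyldimethylsilyloxy)-4,4-dimethyloxolan-2-ol (lactol, anomer mixture)
Conditions: i-Bu2AlH, CH2Cl2, −78 °C; aq. potassium sodium tartrate
Reagents that add atoms: none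
Why: Partial reduction of a lactone with i-Bu2AlH stops at the aluminium acetal at low temperature and gives the lactol, the masked C3 aldehyde.

Step 3
Reactants: 3 (3R)-3-(tert-butyldimethylsilyloxy)-4,4-dimethyloxolan-2-ol; 4 ethyl 2-(bromomethyl)prop-2-enoate
Product: 6 (5S)-5-[(1R)-1-(tert-butyldimethylsilyloxy)-3-hydroxy-2,2-dimethylpropyl]-3-methylideneoxolan-2-one, via hydroxy ester 5 (not isolated)
Conditions: Zn dust, THF/sat. aq. NH4Cl, rt; then TsOH·H2O (cat.), CH2Cl2, rt
Reagents that add atoms: none
Why: Zinc Barbier 2-(ethoxycarbonyl)allylation of the open hydroxy-aldehyde form followed by acid-catalysed lactonization; C3 should be set anti to the C4 silyloxy group by non-chelation control (silyloxy group and tert-alkyl group both turned away from the incoming allylzinc), which is the erythro relation that becomes the cis-diol of ring A.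

Step 4
Reactants: 6 (5S)-5-[(1R)-1-(tert-butyldimethylsilyloxy)-3-hydroxy-2,2-dimethylpropyl]-3-methylideneoxolan-2-one; 7 2-bromo-3-(trimethylsilyl)prop-1-ene
Product: 8 (5S)-5-[(1R)-1-(tert-butyldimethylsilyloxy)-3-hydroxy-2,2-dimethylpropyl]-3-[2-(trimethylsilylmethyl)prop-2-enyl]oxolan-2-one (C1 epimers)
Conditions: 7, Mg, THF, 40 °C; then CuBr·SMe2 (10 mol %), 6, −78 → −30 °C; aq. NH4Cl
Reagents that add atoms: none
Why: Copper-catalysed conjugate addition of the alkenyl Grignard reagent to the exocyclic α-methylene lactone (the first equivalent is spent on the hydroxyl) joins C10 to C9; the new centre C1 forms as an epimer mixture that is erased on enolization in step 6.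

Step 5
Reactants: 8 the conjugate adduct
Product: 9 (3R)-3-(tert-butyldimethylsilyloxy)-2,2-dimethyl-3-[(2S)-5-oxo-4-[2-(trimethylsilylmethyl)prop-2-enyl]oxolan-2-yl]propanal (C1 epimers)
Conditions: Dess–Martin periodinane, NaHCO3, CH2Cl2, 0 °C → rt
Reagents that add atoms: none
Why: Dess–Martin oxidation of the primary neopentyl alcohol gives the non-enolizable C6 aldehyde under neutral conditions that spare the allylsilane and the lactone.

Step 6
Reactants: 9 the lactone aldehyde
Product: 10 4-(tert-butyldimethylsilyloxy)-2-hydroxy-3,3-dimethyl-1-[2-(trimethylsilylmethyl)prop-2-enyl]-6-oxabicyclo[3.2.1]octan-7-one (ring A closed; C11(=O)–O3 bridge across C1 and C3; O4 cis to O3; C6 carbinol either epimer)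
Conditions: LiN(SiMe3)2, THF, −78 °C; AcOH quench
Reagents that add atoms: none
Why: Intramolecular aldol addition of the lactone lithium enolate to the neopentyl aldehyde closes ring A through a chair helped by the gem-dimethyl group; because C11 stays bonded through O3 to C3, the quaternary centre C1 can only form with C11 and O3 cis, so C3 fixes C1, and the C6 carbinol configuration does not matter because it is oxidized next.

Step 7
Reactants: 10 the bridged hydroxy lactone
Product: 11 4-(tert-butyldimethylsilyloxy)-3,3-dimethyl-1-[2-(trimethylsilylmethyl)prop-2-enyl]-6-oxabicyclo[3.2.1]octane-2,7-dione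
Conditions: Dess–Martin periodinane, NaHCO3, CH2Cl2, rt
Reagents that add atoms: none
Why: Dess–Martin oxidation of the hindered secondary carbinol gives the C6 ketone, a β-keto lactone that cannot enolize on either side.

Step 8
Reactants: 11 the bridged keto lactone
Product: 12 tricyclic tertiary alcohol: ring A fused at C1–C6 to a methylidenecyclopentane (C9H2–C10(=CH2)–C12H2), C6–OH, lactone bridge and O4 silyl ether retained, cis ring fusion expected
Conditions: EtAlCl2, CH2Cl2, −78 → −20 °C; aq. NaHCO3
Reagents that add atoms: none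
Why: Intramolecular Hosomi–Sakurai addition: EtAlCl2 activates the chelating β-keto lactone and the allylsilane terminus C12 adds to C6 (5-exo at the carbonyl), leaving the exocyclic methylene on C10; the ring-fusion configuration at C6 is of no consequence because C6 becomes sp2 in step 9.

Step 9
Reactants: 12 the tricyclic tertiary alcohol
Product: 14 cyclopentadiene lactone: ring A-fused 5,5-disubstituted cyclopentadiene (C9=C10(CH3)–C12=C6) with the C11(=O)–O3 bridge and O4 silyl ether, via exocyclic diene 13 (not isolated)
Conditions: Burgess reagent, PhH, 50 °C; then TsOH·H2O (5 mol %), rt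
Reagents that add atoms: none
Why: Burgess dehydration (syn elimination) can only take a C12 hydrogen because C1 and C5 are quaternary, and acid then moves the exocyclic double bond into the ring through the C10/C6 allyl cation to the only cyclopentadiene that the quaternary C1 allows.

Step 10
Reactants: 14 the cyclopentadiene lactone
Product: 15 diene diol: O11–H and O3–H free, O4 tert-butyldimethylsilyl ether, C11 and O3 and O4 all cis on ring A
Conditions: LiAlH4, THF, 0 °C; aq. potassium sodium tartrate
Reagents that add atoms: none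
Why: Hydride reduction of the lactone releases the C11 primary alcohol and the C3 secondary alcohol at once without touching the diene or the silyl ether.

Step 11
Reactants: 15 the diene diol; 16 chloro(dimethyl)vinylsilane
Product: 18 O11 dimethyl(vinyl)silyl ether O3 acetate of the diene diol, via silyl ether 17 (not isolated)
Conditions: 16, Et3N, CH2Cl2, −78 → 0 °C; then Ac2O, DMAP, rt
Reagents that add atoms: acetic anhydride, CC(=O)OC(C)=O
Why: Silylation selects the primary O11–H over the hindered axial O3–H, and DMAP-catalysed acetylation then installs the O3 acetate of the target in the same flask.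

Step 12
Reactants: 18 the silyl-tethered triene
Product: 19 Diels–Alder adduct: norbornene (bridge C1, bridgeheads C6 and C9, alkene C10=C12) with a 1-oxa-2-silacyclohexane ring C1–C11–O–SiMe2–C8–C9, silicon exo on C8
Conditions: PhMe (0.01 M), BHT, 170 °C, sealed tube
Reagents that add atoms: none
Why: Silicon-tethered intramolecular Diels–Alder reaction: the O11–Si tether delivers the vinyl group to the diene face syn to C11 and holds silicon exo, which sets C6, C8 and C9; the silicon-bearing carbon should bond to C9 because the alternative path over C1–C6 runs into the axial C5 methyl and would join it to the fully substituted terminus.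

Step 13
Reactants: 19 the siloxane adduct
Product: 20 norbornene diol: exo C8–OH and C11–OH, O3 acetate, O4 silyl ether
Conditions: H2O2 (30% aq.), KF, KHCO3, THF/MeOH, rt
Reagents that add atoms: hydrogen peroxide, OO
Why: Tamao oxidation of the cyclic alkoxysilane moves C8 from silicon to oxygen with retention, giving the exo alcohol, while the Si–O11 bond is hydrolysed; the hindered alkene and the shielded axial acetate should be inert to buffered peroxide.

Step 14
Reactants: 20 the norbornene diol
Product: 21 O11 acetate with free exo C8–OH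
Conditions: AcCl, 2,4,6-collidine, CH2Cl2, −78 °C
Reagents that add atoms: acetyl chloride, CC(Cl)=O
Why: Low-temperature acylation with a hindered pyridine base discriminates the primary O11–H from the secondary C8–OH.

Step 15
Reactants: 21 the O11 acetate
Product: 22 exo C8 4-bromobenzenesulfonate: O3 and O11 acetates, O4 silyl ether, alkene C10=C12
Conditions: 4-BrC6H4SO2Cl, pyridine, DMAP (cat.), 0 °C
Reagents that add atoms: 4-bromobenzenesulfonyl chloride, O=S(=O)(Cl)c1ccc(Br)cc1
Why: Sulfonylation at oxygen keeps the exo configuration at C8; the homoallylic brosylate is kept cold and used at once.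

Step 16
Reactants: 22 the exo C8 brosylate
Product: 23 nortricyclyl acetate: cyclopropane C8–C9–C10, acetates on O3, O11 and O12 (O12 on the C7 side), O4 silyl ether
Conditions: AcOH, NaOAc, 50 °C
Reagents that add atoms: acetic acid, CC(=O)O
Why: Ionization of the exo C8 brosylate is assisted from the endo side by the C10=C12 π bond, so C8–C10 forms with inversion at C8 while the charge moves to C12 of a bisected cyclopropylcarbinyl (nortricyclyl) cation, which acetic acid captures at C12. The closest known reaction type is the acetolysis of exo-5-norbornen-2-yl arenesulfonates to 3-nortricyclyl acetates. The cyclopropane closes in a 3-exo-trig mode, the alkene being attacked at its methyl-bearing carbon C10 by the carbon already tied to it through C9. C8 and C10 are fixed by the cage, since only the exo leaving group and the endo alkene face can bond, and C12 is set by the face on which acetate arrives. The step needs capture at C12 and not at C8, and on the lobe facing C7; in this ionizing, weakly nucleophilic medium the bridged ion should relax to the bisected cation, whose lobe facing C1 is shielded by the ring A methylene C2 held over it by the quaternary bridge carbon. The C10 methyl raises the donor ability of the alkene, and the acetate buffer keeps the liberated sulfonic acid from opening the cyclopropane or cleaving the silyl ether.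

Step 17
Reactants: 23 the nortricyclyl acetate
Product: 24 CNP0197219.1 (target)
Conditions: HF·pyridine, pyridine, THF, 0 °C → rt
Reagents that add atoms: none
Why: Fluoride cleavage of the silyl ether under buffered, non-basic conditions frees O4–H without O3-to-O4 acetyl migration, acetate hydrolysis or ionization of the cyclopropylcarbinyl acetate.

**Compound list**

1 | D-(−)-pantolactone, (3R)-3-hydroxy-4,4-dimethyloxolan-2-one | CC1(C)COC(=O)[C@@H]1O | starting material
2 | (3R)-3-(tert-butyldimethylsilyloxy)-4,4-dimethyloxolan-2-one | CC1(C)COC(=O)[C@@H]1O[Si](C)(C)C(C)(C)C | intermediate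
3 | (3R)-3-(tert-butyldimethylsilyloxy)-4,4-dimethyloxolan-2-ol, anomer mixture | CC1(C)COC(O)[C@@H]1O[Si](C)(C)C(C)(C)C | intermediate
4 | ethyl 2-(bromomethyl)prop-2-enoate | C=C(CBr)C(=O)OCC | starting material
5 | ethyl (4S,5R)-5-(tert-butyldimethylsilyloxy)-4,7-dihydroxy-6,6-dimethyl-2-methylideneheptanoate | CCOC(=O)C(=C)C[C@H](O)[C@H](O[Si](C)(C)C(C)(C)C)C(C)(C)CO | intermediate
6 | (5S)-5-[(1R)-1-(tert-butyldimethylsilyloxy)-3-hydroxy-2,2-dimethylpropyl]-3-methylideneoxolan-2-one | C=C1C[C@H](OC1=O)[C@H](O[Si](C)(C)C(C)(C)C)C(C)(C)CO | intermediate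
7 | 2-bromo-3-(trimethylsilyl)prop-1-ene | C=C(Br)C[Si](C)(C)C | starting material
8 | (5S)-5-[(1R)-1-(tert-butyldimethylsilyloxy)-3-hydroxy-2,2-dimethylpropyl]-3-[2-(trimethylsilylmethyl)prop-2-enyl]oxolan-2-one, C1 epimers | C=C(C[Si](C)(C)C)CC1C[C@H](OC1=O)[C@H](O[Si](C)(C)C(C)(C)C)C(C)(C)CO | intermediate
9 | (3R)-3-(tert-butyldimethylsilyloxy)-2,2-dimethyl-3-[(2S)-5-oxo-4-[2-(trimethylsilylmethyl)prop-2-enyl]oxolan-2-yl]propanal, C1 epimers | C=C(C[Si](C)(C)C)CC1C[C@H](OC1=O)[C@H](O[Si](C)(C)C(C)(C)C)C(C)(C)C=O | intermediate
10 | 4-(tert-butyldimethylsilyloxy)-2-hydroxy-3,3-dimethyl-1-[2-(trimethylsilylmethyl)prop-2-enyl]-6-oxabicyclo[3.2.1]octan-7-one, C6 carbinol either epimer | O=C1O[C@H]2C[C@]1(CC(=C)C[Si](C)(C)C)C(O)C(C)(C)[C@H]2O[Si](C)(C)C(C)(C)C | intermediate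
11 | 4-(tert-butyldimethylsilyloxy)-3,3-dimethyl-1-[2-(trimethylsilylmethyl)prop-2-enyl]-6-oxabicyclo[3.2.1]octane-2,7-dione | O=C1O[C@H]2C[C@]1(CC(=C)C[Si](C)(C)C)C(=O)C(C)(C)[C@H]2O[Si](C)(C)C(C)(C)C | intermediate
12 | tricyclic tertiary alcohol: ring A cis-fused at C1–C6 to a methylidenecyclopentane, C6–OH, C11(=O)–O3 lactone bridge, O4 silyl ether | O=C1O[C@H]2C[C@@]13CC(=C)C[C@]3(O)C(C)(C)[C@H]2O[Si](C)(C)C(C)(C)C | intermediate
13 | cross-conjugated diene lactone (C6=C12 and exocyclic C10=CH2) | O=C1O[C@H]2C[C@@]13CC(=C)C=C3C(C)(C)[C@H]2O[Si](C)(C)C(C)(C)C | intermediate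
14 | cyclopentadiene lactone (C9=C10(CH3)–C12=C6), C11(=O)–O3 bridge, O4 silyl ether | O=C1O[C@H]2C[C@@]13C=C(C)C=C3C(C)(C)[C@H]2O[Si](C)(C)C(C)(C)C | intermediate
15 | diene diol: C11 hydroxymethyl, axial O3–H, O4 silyl ether, all cis on ring A | OC[C@]12C[C@H](O)[C@H](O[Si](C)(C)C(C)(C)C)C(C)(C)C1=CC(C)=C2 | intermediate
16 | chloro(dimethyl)vinylsilane | C=C[Si](C)(C)Cl | starting material
17 | O11 dimethyl(vinyl)silyl ether of 15 | C=C[Si](C)(C)OC[C@]12C[C@H](O)[C@H](O[Si](C)(C)C(C)(C)C)C(C)(C)C1=CC(C)=C2 | intermediate
18 | O11 dimethyl(vinyl)silyl ether O3 acetate | C=C[Si](C)(C)OC[C@]12C[C@H](OC(C)=O)[C@H](O[Si](C)(C)C(C)(C)C)C(C)(C)C1=CC(C)=C2 | intermediate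
19 | Diels–Alder adduct: norbornene with oxasilacyclohexane ring, silicon exo on C8 | C[Si]1(C)OC[C@]23C[C@H](OC(C)=O)[C@H](O[Si](C)(C)C(C)(C)C)C(C)(C)[C@]24C[C@H]1[C@H]3C(C)=C4 | intermediate
20 | norbornene diol: exo C8–OH and C11–OH | OC[C@]12C[C@H](OC(C)=O)[C@H](O[Si](C)(C)C(C)(C)C)C(C)(C)[C@]13C[C@H](O)[C@H]2C(C)=C3 | intermediate
21 | O11 acetate with free exo C8–OH | CC(=O)OC[C@]12C[C@H](OC(C)=O)[C@H](O[Si](C)(C)C(C)(C)C)C(C)(C)[C@]13C[C@H](O)[C@H]2C(C)=C3 | intermediate
22 | exo C8 4-bromobenzenesulfonate (key-step precursor) | CC(=O)OC[C@]12C[C@H](OC(C)=O)[C@H](O[Si](C)(C)C(C)(C)C)C(C)(C)[C@]13C[C@H](OS(=O)(=O)c4ccc(Br)cc4)[C@H]2C(C)=C3 | intermediate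
23 | nortricyclyl triacetate with O4 silyl ether (key-step product) | CC(=O)OC[C@]12C[C@H](OC(C)=O)[C@H](O[Si](C)(C)C(C)(C)C)C(C)(C)[C@]13C[C@@H]1[C@H]2[C@]1(C)[C@H]3OC(C)=O | intermediate
24 | CNP0197219.1 | CC(=O)OC[C@]12C[C@H](OC(C)=O)[C@H](O)C(C)(C)[C@]13C[C@@H]1[C@H]2[C@]1(C)[C@H]3OC(C)=O | target

**Step count and risks**

Total: 17 steps. Longest linear sequence: 17 steps (1 to 24).

Step 16 (key step). What may go wrong: the delocalized cation may be captured on the C12 lobe facing C1, anti to the new C8–C10 bond, or at C8, returning the norbornene. Fallback: from 22, solvolysis in buffered aqueous acetone (2,6-lutidine, 40 °C) would give the C12 carbinols F1 as an epimer mixture; any C8 carbinol formed by return is compound 21 and goes back through step 15. The carbinols are then equilibrated by reversible hydrogen transfer through the C12 ketone with the ruthenium hydride [(η5-Ph4C4CO)2H]Ru2(CO)4(μ-H) (2 mol %, toluene, 80 °C). This should enrich the less strained carbinol F2, whose hydroxyl lies on the C7 side, and acetylation of F2 (Ac2O, DMAP, pyridine) rejoins the route at 23.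

Step 12. What may go wrong: cycloaddition at the doubly neopentyl terminus C6 may be slow, so that bonding of the tethered carbon to C6 or thermal alkyl migration in the heated cyclopentadiene competes. Fallback: from 18, the labile silyl ether is cleaved (citric acid, MeOH, 0 °C) to the primary alcohol F3, which is heated with dibutyl vinylboronate (C=CB(OCCCC)OCCCC; toluene, 4 Å molecular sieves, 110–140 °C). Transesterification gives the mixed vinylboronate F4, a more reactive tethered dienophile, and intramolecular Diels–Alder reaction gives the cyclic boronate F5. Oxidation with Me3NO·2H2O (THF, rt) replaces boron on C8 by hydroxyl with retention and rejoins the route at 20.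

Step 8. What may go wrong: carbon–carbon bond formation at the ketone flanked by two quaternary carbons may fail, with protodesilylation of the allylsilane taking over. Fallback: from 11, ozonolysis of the 1,1-disubstituted alkene (ozone, CH2Cl2/MeOH, −78 °C; Me2S) and loss of the α-silyl group on work-up (KF, MeOH) give the 1,4-diketone F6. Acid-catalysed aldol condensation (TsOH, toluene, reflux with water removal) closes the cyclopentenone F7 (C6=C12–C10(=O)). MeMgBr/CeCl3 (THF, −78 °C) adds to the enone carbonyl to give the tertiary allylic alcohol F8, and catalytic TsOH dehydrates it through the allyl cation to 14, where the route is rejoined.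

**Further compounds**

F1 | step 16 | C12 carbinols of the nortricyclane (epimer mixture; O3 and O11 acetates, O4 silyl ether) | CC(=O)OC[C@]12C[C@H](OC(C)=O)[C@H](O[Si](C)(C)C(C)(C)C)C(C)(C)[C@]13C[C@@H]1[C@H]2[C@]1(C)C3O
F2 | step 16 | C12 carbinol with the hydroxyl on the C7 side | CC(=O)OC[C@]12C[C@H](OC(C)=O)[C@H](O[Si](C)(C)C(C)(C)C)C(C)(C)[C@]13C[C@@H]1[C@H]2[C@]1(C)[C@H]3O
F3 | step 12 | diene primary alcohol with O3 acetate and O4 silyl ether | OC[C@]12C[C@H](OC(C)=O)[C@H](O[Si](C)(C)C(C)(C)C)C(C)(C)C1=CC(C)=C2
F4 | step 12 | O11 butoxy(vinyl)boryl ether of F3 | C=CB(OCCCC)OC[C@]12C[C@H](OC(C)=O)[C@H](O[Si](C)(C)C(C)(C)C)C(C)(C)C1=CC(C)=C2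
F5 | step 12 | Diels–Alder adduct with oxaborinane ring, boron exo on C8 | CCCCOB1OC[C@]23C[C@H](OC(C)=O)[C@H](O[Si](C)(C)C(C)(C)C)C(C)(C)[C@]24C[C@H]1[C@H]3C(C)=C4
F6 | step 8 | 1-(2-oxopropyl) bridged keto lactone (1,4-diketone) | O=C1O[C@H]2C[C@]1(CC(C)=O)C(=O)C(C)(C)[C@H]2O[Si](C)(C)C(C)(C)C
F7 | step 8 | ring A-fused cyclopentenone lactone (C6=C12–C10(=O)) | O=C1O[C@H]2C[C@@]13CC(=O)C=C3C(C)(C)[C@H]2O[Si](C)(C)C(C)(C)C
F8 | step 8 | tertiary allylic alcohol at C10 (C10 epimers) | O=C1O[C@H]2C[C@@]13CC(C)(O)C=C3C(C)(C)[C@H]2O[Si](C)(C)C(C)(C)C
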